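The C5 side chain is cut at its C=C bond (Wittig, back to a C5 CH2OH group). Then C3a–C7a, C6–C7 and C7–O are cut in one move, which unravels ring A and the dihydrofuran ring to an acyclic ethynyl ether carrying a furan. The C2–C3 bond is cut last (aldol).
Enabling feature: ring A has oxygen on two neighbouring carbons, C7a (O1) and C7 (OMe), right at the C3a–C7a fusion, and a carbon substituent only at C5. A furan held through its C2 by the chain C3–C2–O1–C≡CH maps onto this pattern: its ring oxygen ends on the terminal alkyne carbon (C7) and its C4 substituent ends at C5.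
Forward: a bought 2,4-disubstituted furan is homologated to a furan-2-ylacetyl imide, joined to veratraldehyde (C2–C3), reduced, silylated and O-ethynylated. One gold-catalysed isomerisation then closes the dihydrofuran ring and ring A together; the veratryl ring is present from the aldol on.
Stereochemistry: both centres come from a single Evans syn-aldol with (S)-4-benzyloxazolidin-2-one. Syn in the chain becomes trans-(2S,3R) in the ring, and no later step breaks a bond at C2 or C3.
End game: O-methylation at C7, desilylation, tandem MnO2/Wittig homologation at C5, i-Bu2AlH reduction.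

Key step: step 9

Remark: all intermediates carry the benzofuran numbering of the target (O1, C2, C3, C3a, C4–C7, C7a), and the bromofuran ester and the Reformatsky reagent (as its ether solution) are taken to be catalogue compounds.

Step 1
Reactants: 1 methyl 5-bromofuran-3-carboxylate; 2 (2-tert-butoxy-2-oxoethyl)zinc bromide
Product: 3 methyl 5-(2-tert-butoxy-2-oxoethyl)furan-3-carboxylate
Conditions: Pd2(dba)3 (2.5 mol %), XPhos (10 mol %), THF, 60 °C
Reagents that add atoms: none
Why: Negishi-type cross-coupling of a Reformatsky reagent: the 2-bromofuran, activated by its C4 ester, should add readily to zerovalent palladium and the mild zinc enolate spares both esters, so that the 2,4-pattern of the furan (future C3a and C5) is fixed by the position of the bromine instead of by a lithiation of uncertain regiochemistry.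

Step 2
Reactants: 3 methyl 5-(2-tert-butoxy-2-oxoethyl)furan-3-carboxylate
Product: 4 2-[4-(methoxycarbonyl)furan-2-yl]acetic acid
Conditions: CF3CO2H, CH2Cl2, 0 °C to rt
Reagents that add atoms: none
Why: Acidolysis of a tert-butyl ester (E1 loss of 2-methylpropene) leaves the methyl ester intact, and the furan survives the acid because the C4 ester deactivates it towards protonation and tert-butylation.

Step 3
Reactants: 4 2-[4-(methoxycarbonyl)furan-2-yl]acetic acid; 5 (S)-4-benzyloxazolidin-2-one
Product: 7 methyl 5-{2-[(4S)-4-benzyl-2-oxo-1,3-oxazolidin-3-yl]-2-oxoethyl}furan-3-carboxylate, via mixed pivalic anhydride 6 (not isolated)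
Conditions: t-BuCOCl, Et3N, THF, −20 °C; then LiCl, 5, −20 °C to rt
Reagents that add atoms: pivaloyl chloride, CC(C)(C)C(=O)Cl (atoms kept in 6 only)
Why: N-Acylation of an Evans oxazolidinone through a mixed pivalic anhydride in the LiCl/Et3N variant, in which the hindered pivaloyl carbonyl steers attack to the furylacetyl carbonyl and no strong base meets the acidic CH2 group.

Step 4
Reactants: 7 methyl 5-{2-[(4S)-4-benzyl-2-oxo-1,3-oxazolidin-3-yl]-2-oxoethyl}furan-3-carboxylate; 8 veratraldehyde (3,4-dimethoxybenzaldehyde)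
Product: 11 (4S)-4-benzyl-3-{(2R,3S)-3-(3,4-dimethoxyphenyl)-3-hydroxy-2-[4-(methoxycarbonyl)furan-2-yl]propanoyl}-1,3-oxazolidin-2-one (syn aldol), via Z boron enolate 9 (not isolated), via boron aldolate 10 (not isolated)
Conditions: n-Bu2BOTf, Et3N, CH2Cl2, −78 to 0 °C; 8, −78 to 0 °C; then H2O2, MeOH, pH 7 buffer, 0 °C
Reagents that add atoms: di-n-butylboron triflate, CCCCB(CCCC)OS(=O)(=O)C(F)(F)F (atoms kept in 9 and 10 only)
Why: Evans syn-aldol reaction: soft enolisation gives the Z boron enolate 9, which adds to 8 through a Zimmerman–Traxler chair on the enolate face away from the benzyl group with the imide dipoles opposed, so that the auxiliary sets both new stereocentres (future C2 as S and future C3) in the syn relation.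

Step 5
Reactants: 11 syn-aldol imide
Product: 13 (1S,2R)-1-(3,4-dimethoxyphenyl)-2-[4-(hydroxymethyl)furan-2-yl]propane-1,3-diol, via diol ester 12 (not isolated)
Conditions: LiBH4, MeOH, THF, 0 °C, then 45 °C
Reagents that add atoms: none
Why: Reductive removal of the auxiliary with LiBH4 is fast at 0 °C and takes away the carbonyl group that could allow retro-aldol cleavage or epimerisation, after which the robust diol ester 12 can be warmed with the methanol-activated borohydride to reduce the furoate ester too, no bond at either stereocentre being touched.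

Step 6
Reactants: 13 (1S,2R)-1-(3,4-dimethoxyphenyl)-2-[4-(hydroxymethyl)furan-2-yl]propane-1,3-diol
Product: 14 (1S,2R)-1-(3,4-dimethoxyphenyl)-3-(triisopropylsilyloxy)-2-{4-[(triisopropylsilyloxy)methyl]furan-2-yl}propan-1-ol
Conditions: i-Pr3SiCl (2.2 equiv), imidazole, DMF, 0 °C to rt
Reagents that add atoms: chlorotriisopropylsilane, CC(C)[Si](Cl)(C(C)C)C(C)C
Why: Sterically controlled silylation: the bulky chlorosilane should take the two primary hydroxyl groups and leave the hindered secondary benzylic one free, and triisopropylsilyl is preferred to smaller silyl groups because it resists O-to-O migration in the alkoxide of the following step.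

Step 7
Reactants: 14 bis-silylated secondary alcohol; 15 trichloroethylene
Product: 17 (E)-1,2-dichlorovinyl ether of 14 (1S,2R), via potassium alkoxide 16 (not isolated)
Conditions: KH, THF, 0 °C to rt; 15, −50 °C to rt
Reagents that add atoms: potassium hydride, [K+].[H-] (potassium kept in 16 only)
Why: First half of the trichloroethylene route to alkynyl ethers: base converts 15 into dichloroacetylene, to which the alkoxide 16 adds in anti fashion to give the E-1,2-dichlorovinyl ether, and since only the O–H bond of 14 is broken the stereocentres are retained.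

Step 8
Reactants: 17 (E)-1,2-dichlorovinyl ether
Product: 20 (1S,2R)-1-(3,4-dimethoxyphenyl)-1-(ethynyloxy)-3-(triisopropylsilyloxy)-2-{4-[(triisopropylsilyloxy)methyl]furan-2-yl}propane, via chloroethynyl ether 18 (not isolated), via lithium acetylide 19 (not isolated)
Conditions: n-BuLi (2.4 equiv), THF, −78 °C; then H2O, −78 to 0 °C
Reagents that add atoms: n-butyllithium, [Li]CCCC (lithium kept in 19 only)
Why: Second half of the trichloroethylene route: dehydrochlorination to 18 and chlorine–lithium exchange to 19 run at −78 °C, where furan lithiation, retro-ene fragmentation and [3,3] shift of the benzylic ether should not compete, and cold neutral protonation, rapid filtration through Et3N-deactivated silica and immediate use keep the labile terminal ether intact.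

Step 9
Reactants: 20 furan-tethered ethynyl ether
Product: 22 (2S,3R)-2-(3,4-dimethoxyphenyl)-3,5-bis[(triisopropylsilyloxy)methyl]-2,3-dihydrobenzofuran-7-ol, via fused oxepine 21 (not isolated)
Conditions: Ph3PAuNTf2 (3 mol %), 4 Å molecular sieves, CH2Cl2, −20 to 0 °C, slow addition of 20
Reagents that add atoms: none
Why: Ph3PAuNTf2 (monovalent gold) binds the ethynyl ether, whose oxygen lone pair makes the O-bearing carbon the electrophilic end, and furan C2 attacks it in a 5-exo-dig closure that forms C3a–C7a and with it the dihydrofuran ring, leaving a cyclopropyl gold carbenoid with the metal on the terminal carbon. Opening of the cyclopropane and of the furan C2–O bond gives a gold-stabilised dienal carbene whose aldehyde oxygen adds to the carbene carbon (C7–O), releasing the catalyst and the oxepine 21; its 6π electrocyclic valence tautomerisation to the arene oxide forms C6–C7 and so closes the six-membered ring A. The arene oxide opens at its C6–O bond, because the cation so formed is stabilised by O1 on C7a, and loss of the C7 proton leaves the hydroxyl group on C7 alone. The closest known reaction is the gold-catalysed furan–yne phenol synthesis, which has been run on furans tethered to alkynyl ethers to give 2,3-dihydrobenzofuran-7-ols. No stereocentre is created: C2 and C3 lie in the tether, no bond to them is broken, and the syn chain can only fold into the trans-2,3 ring. The furan has to outrun the veratryl ring as nucleophile and also outrun ionisation, retro-ene loss, [3,3] shift and hydration of the benzylic ether, which its higher nucleophilicity, the unstrained five-membered closure, the low temperature, the slow addition and the sieves should secure, while the 2,4-substitution of the furan places the side-chain carbon at C5.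

Step 10
Reactants: 22 7-hydroxy dihydrobenzofuran
Product: 23 (2S,3R)-2-(3,4-dimethoxyphenyl)-7-methoxy-3,5-bis[(triisopropylsilyloxy)methyl]-2,3-dihydrobenzofuran
Conditions: MeI, K2CO3, acetone, 40 °C
Reagents that add atoms: iodomethane, CI
Why: Williamson ether synthesis on the only acidic hydroxyl group, under conditions to which the silyl ethers and the benzylic ether stereocentre are inert.

Step 11
Reactants: 23 7-methoxy bis-silyl ether
Product: 24 [(2S,3R)-2-(3,4-dimethoxyphenyl)-7-methoxy-2,3-dihydrobenzofuran-3,5-diyl]dimethanol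
Conditions: n-Bu4NF, THF, 0 °C to rt
Reagents that add atoms: none
Why: Fluoride-induced desilylation, driven by the strength of the Si–F bond, frees both primary alcohols without touching any other group.

Step 12
Reactants: 24 diol; 25 ethyl (triphenylphosphoranylidene)acetate
Product: 27 ethyl (E)-3-[(2S,3R)-2-(3,4-dimethoxyphenyl)-3-(hydroxymethyl)-7-methoxy-2,3-dihydrobenzofuran-5-yl]acrylate, via aldehyde 26 (not isolated)
Conditions: MnO2, 25, CH2Cl2, rt to reflux
Reagents that add atoms: none
Why: Tandem oxidation–Wittig process: MnO2 oxidises only the benzylic C5 hydroxymethyl group (the C3 hydroxymethyl group is an ordinary primary alcohol), and the ester-stabilised ylide 25 traps aldehyde 26 as it forms to give the E-enoate, as is usual for such ylides and aromatic aldehydes.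

Step 13
Reactants: 27 E-enoate
Product: 28 Hierochin B, (E)-3-[(2S,3R)-2-(3,4-dimethoxyphenyl)-3-(hydroxymethyl)-7-methoxy-2,3-dihydrobenzofuran-5-yl]prop-2-en-1-ol
Conditions: i-Bu2AlH (4 equiv), CH2Cl2, −78 °C
Reagents that add atoms: none
Why: 1,2-Reduction of an α,β-unsaturated ester with i-Bu2AlH gives the allylic alcohol with the E double bond retained, the free hydroxyl group merely consuming one equivalent of hydride.

Compound list
1 | methyl 5-bromofuran-3-carboxylate | COC(=O)c1coc(Br)c1 | starting material
2 | (2-tert-butoxy-2-oxoethyl)zinc bromide | CC(C)(C)OC(=O)C[Zn]Br | starting material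
3 | methyl 5-(2-tert-butoxy-2-oxoethyl)furan-3-carboxylate | COC(=O)c1coc(CC(=O)OC(C)(C)C)c1 | intermediate
4 | 2-[4-(methoxycarbonyl)furan-2-yl]acetic acid | COC(=O)c1coc(CC(=O)O)c1 | intermediate
5 | (S)-4-benzyloxazolidin-2-one | O=C1N[C@@H](Cc2ccccc2)CO1 | starting material
6 | 2-[4-(methoxycarbonyl)furan-2-yl]acetic pivalic anhydride | COC(=O)c1coc(CC(=O)OC(=O)C(C)(C)C)c1 | intermediate
7 | methyl 5-{2-[(4S)-4-benzyl-2-oxo-1,3-oxazolidin-3-yl]-2-oxoethyl}furan-3-carboxylate | COC(=O)c1coc(CC(=O)N2[C@@H](Cc3ccccc3)COC2=O)c1 | intermediate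
8 | veratraldehyde | COc1ccc(C=O)cc1OC | starting material
9 | (Z)-di-n-butylboron enolate of 7 | CCCCB(CCCC)O/C(=C\c1cc(C(=O)OC)co1)N1[C@@H](Cc2ccccc2)COC1=O | intermediate
10 | di-n-butylboron aldolate of 11 | COc1ccc([C@@H](OB(CCCC)CCCC)[C@@H](C(=O)N2[C@@H](Cc3ccccc3)COC2=O)c2cc(C(=O)OC)co2)cc1OC | intermediate
11 | (4S)-4-benzyl-3-{(2R,3S)-3-(3,4-dimethoxyphenyl)-3-hydroxy-2-[4-(methoxycarbonyl)furan-2-yl]propanoyl}-1,3-oxazolidin-2-one | COc1ccc([C@@H](O)[C@@H](C(=O)N2[C@@H](Cc3ccccc3)COC2=O)c2cc(C(=O)OC)co2)cc1OC | intermediate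
12 | methyl 5-[(1S,2R)-1-(3,4-dimethoxyphenyl)-1,3-dihydroxypropan-2-yl]furan-3-carboxylate | COc1ccc([C@@H](O)[C@@H](CO)c2cc(C(=O)OC)co2)cc1OC | intermediate
13 | (1S,2R)-1-(3,4-dimethoxyphenyl)-2-[4-(hydroxymethyl)furan-2-yl]propane-1,3-diol | COc1ccc([C@@H](O)[C@@H](CO)c2cc(CO)co2)cc1OC | intermediate
14 | (1S,2R)-1-(3,4-dimethoxyphenyl)-3-(triisopropylsilyloxy)-2-{4-[(triisopropylsilyloxy)methyl]furan-2-yl}propan-1-ol | COc1ccc([C@@H](O)[C@@H](CO[Si](C(C)C)(C(C)C)C(C)C)c2cc(CO[Si](C(C)C)(C(C)C)C(C)C)co2)cc1OC | intermediate
15 | trichloroethylene | ClC=C(Cl)Cl | starting material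
16 | potassium alkoxide of 14 | COc1ccc([C@@H]([O-])[C@@H](CO[Si](C(C)C)(C(C)C)C(C)C)c2cc(CO[Si](C(C)C)(C(C)C)C(C)C)co2)cc1OC.[K+] | intermediate
17 | (E)-1,2-dichlorovinyl ether of 14 | COc1ccc([C@@H](O/C(Cl)=C\Cl)[C@@H](CO[Si](C(C)C)(C(C)C)C(C)C)c2cc(CO[Si](C(C)C)(C(C)C)C(C)C)co2)cc1OC | intermediate
18 | chloroethynyl ether of 14 | COc1ccc([C@@H](OC#CCl)[C@@H](CO[Si](C(C)C)(C(C)C)C(C)C)c2cc(CO[Si](C(C)C)(C(C)C)C(C)C)co2)cc1OC | intermediate
19 | lithium acetylide of 20 | COc1ccc([C@@H](OC#C[Li])[C@@H](CO[Si](C(C)C)(C(C)C)C(C)C)c2cc(CO[Si](C(C)C)(C(C)C)C(C)C)co2)cc1OC | intermediate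
20 | (1S,2R)-1-(3,4-dimethoxyphenyl)-1-(ethynyloxy)-3-(triisopropylsilyloxy)-2-{4-[(triisopropylsilyloxy)methyl]furan-2-yl}propane | COc1ccc([C@@H](OC#C)[C@@H](CO[Si](C(C)C)(C(C)C)C(C)C)c2cc(CO[Si](C(C)C)(C(C)C)C(C)C)co2)cc1OC | intermediate
21 | 2,3-dihydrofuro[2,3-c]oxepine, the valence tautomer of the C6–C7 arene oxide (oxepine oxygen between C6 and C7; substituents as in 22) | COc1ccc([C@H]2OC3=COC=C(CO[Si](C(C)C)(C(C)C)C(C)C)C=C3[C@@H]2CO[Si](C(C)C)(C(C)C)C(C)C)cc1OC | intermediate
22 | (2S,3R)-2-(3,4-dimethoxyphenyl)-3,5-bis[(triisopropylsilyloxy)methyl]-2,3-dihydrobenzofuran-7-ol | COc1ccc([C@H]2Oc3c(O)cc(CO[Si](C(C)C)(C(C)C)C(C)C)cc3[C@@H]2CO[Si](C(C)C)(C(C)C)C(C)C)cc1OC | intermediate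
23 | (2S,3R)-2-(3,4-dimethoxyphenyl)-7-methoxy-3,5-bis[(triisopropylsilyloxy)methyl]-2,3-dihydrobenzofuran | COc1ccc([C@H]2Oc3c(OC)cc(CO[Si](C(C)C)(C(C)C)C(C)C)cc3[C@@H]2CO[Si](C(C)C)(C(C)C)C(C)C)cc1OC | intermediate
24 | [(2S,3R)-2-(3,4-dimethoxyphenyl)-7-methoxy-2,3-dihydrobenzofuran-3,5-diyl]dimethanol | COc1ccc([C@H]2Oc3c(OC)cc(CO)cc3[C@@H]2CO)cc1OC | intermediate
25 | ethyl (triphenylphosphoranylidene)acetate | CCOC(=O)C=P(c1ccccc1)(c1ccccc1)c1ccccc1 | starting material
26 | (2S,3R)-2-(3,4-dimethoxyphenyl)-3-(hydroxymethyl)-7-methoxy-2,3-dihydrobenzofuran-5-carbaldehyde | COc1ccc([C@H]2Oc3c(OC)cc(C=O)cc3[C@@H]2CO)cc1OC | intermediate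
27 | ethyl (E)-3-[(2S,3R)-2-(3,4-dimethoxyphenyl)-3-(hydroxymethyl)-7-methoxy-2,3-dihydrobenzofuran-5-yl]acrylate | COc1ccc([C@H]2Oc3c(OC)cc(/C=C/C(=O)OCC)cc3[C@@H]2CO)cc1OC | intermediate
28 | Hierochin B | COc1ccc([C@H]2Oc3c(OC)cc(/C=C/CO)cc3[C@@H]2CO)cc1OC | target

Total step count: 13. Longest linear sequence: 13 steps (1 to 28); 2, 5, 8, 15 and 25 enter as bought compounds.

Steps most likely to fail

Step 9. The gold-bound ethynyl ether resembles a ketene oxonium ion sitting on a veratryl-stabilised benzylic carbon. Several processes may therefore outrun the ring closure: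
- heterolysis of the C2–O1 bond
- retro-ene or [3,3] loss of the ether
- hydration
- intermolecular attack at the unsubstituted furan α-position (future C6)

In the fallback, ring A is not built from the furan but taken from ferulic acid through an auxiliary-controlled oxidative 8–5' phenol coupling. It sets out from bought 4-benzyloxazolidin-2-one F8, as the enantiomer that delivers (2S,3S)-F3. This is N-acylated with commercial (E)-4-acetoxy-3-methoxycinnamic acid (CC(=O)Oc1ccc(/C=C/C(=O)O)cc1OC; DCC, DMAP, CH2Cl2) to the O-acetylferuloyl imide F1. Pyrrolidine in CH2Cl2 at 0 °C removes the phenolic acetate and gives the feruloyl imide F2. Ag2O in CH2Cl2 then couples two molecules of F2: the carbon α to the imide carbonyl of one bonds to the ring carbon ortho to the phenol of the other, and that phenol oxygen closes onto the quinone methide. This gives the trans-(2S,3S) dihydrobenzofuran bis-imide F3. Only moderate control by the auxiliary is to be expected, so F3 is separated from its (2R,3R) diastereomer by chromatography. MeI and K2CO3 in acetone give the veratryl bis-imide F4. LiBH4 (MeOH, THF, 0 °C) reduces both imides, and the sequence comes back to the route at 28.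

Step 8. The terminal ethynyl ether may be lost during work-up and concentration. The likely processes are retro-ene fragmentation to ketene and the conjugated alkene, [3,3] shift into the veratryl ring, or acid-catalysed hydration to the acetate. The fallback moves purification and storage to a capped alkyne. It sets out from 17, which is taken to the acetylide 19 as before. Quenching with Me3SiCl at −78 °C instead of water gives the trimethylsilylethynyl ether F5. This should resist hydration and fragmentation well enough to be chromatographed and kept cold. K2CO3 in MeOH at 0 °C releases the terminal alkyne just before use, and the fallback comes back to the route at 20.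

Step 7. In the potassium alkoxide the neighbouring triisopropylsilyl group may migrate from the primary to the secondary oxygen. The hindered alkoxide may also add to dichloroacetylene too slowly. The fallback avoids any alkoxide. It sets out from 14, which is formylated (HCO2H, DCC, DMAP, CH2Cl2) to the formate ester F6. Wittig-type dichloromethylenation of the formyl carbonyl (PPh3, CCl4, THF, 60 °C) gives the 2,2-dichlorovinyl ether F7. n-BuLi in THF at −78 °C removes HCl from F7. The fallback comes back to the route at 18, which goes on to 19 and 20 in the same flask as in step 8.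

Further compounds
F1 | step 9 | 3-[(E)-3-(4-acetoxy-3-methoxyphenyl)acryloyl]-4-benzyl-1,3-oxazolidin-2-one | CC(=O)Oc1ccc(/C=C/C(=O)N2C(Cc3ccccc3)COC2=O)cc1OC
F2 | step 9 | 4-benzyl-3-[(E)-3-(4-hydroxy-3-methoxyphenyl)acryloyl]-1,3-oxazolidin-2-one | COc1cc(/C=C/C(=O)N2C(Cc3ccccc3)COC2=O)ccc1O
F3 | step 9 | trans-(2S,3S)-2-(4-hydroxy-3-methoxyphenyl)-7-methoxy-2,3-dihydrobenzofuran carrying the 4-benzyl-2-oxooxazolidine-3-carbonyl group at C3 and the (E)-2-(4-benzyl-2-oxooxazolidine-3-carbonyl)vinyl group at C5 | COc1cc([C@H]2Oc3c(OC)cc(/C=C/C(=O)N4C(Cc5ccccc5)COC4=O)cc3[C@@H]2C(=O)N2C(Cc3ccccc3)COC2=O)ccc1O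
F4 | step 9 | O-methyl ether of F3 (3,4-dimethoxyphenyl at C2) | COc1ccc([C@H]2Oc3c(OC)cc(/C=C/C(=O)N4C(Cc5ccccc5)COC4=O)cc3[C@@H]2C(=O)N2C(Cc3ccccc3)COC2=O)cc1OC
F5 | step 8 | (trimethylsilyl)ethynyl ether of 14 (1S,2R) | COc1ccc([C@@H](OC#C[Si](C)(C)C)[C@@H](CO[Si](C(C)C)(C(C)C)C(C)C)c2cc(CO[Si](C(C)C)(C(C)C)C(C)C)co2)cc1OC
F6 | step 7 | formate ester of 14 (1S,2R) | COc1ccc([C@@H](OC=O)[C@@H](CO[Si](C(C)C)(C(C)C)C(C)C)c2cc(CO[Si](C(C)C)(C(C)C)C(C)C)co2)cc1OC
F7 | step 7 | 2,2-dichlorovinyl ether of 14 (1S,2R) | COc1ccc([C@@H](OC=C(Cl)Cl)[C@@H](CO[Si](C(C)C)(C(C)C)C(C)C)c2cc(CO[Si](C(C)C)(C(C)C)C(C)C)co2)cc1OC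
F8 | step 9 | 4-benzyloxazolidin-2-one (a single enantiomer; auxiliary stereochemistry not shown here or in F1–F4) | O=C1NC(Cc2ccccc2)CO1
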